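**Retrosynthetic overview**
- Ring C: flavonol 30 comes from Algar–Flynn–Oyamada closure (O1–C2 bond and C3 hydroxyl) of 2'-hydroxychalcone 27. The C4–C4a bond of the chalcone comes from adding the ring A aryllithium 25 to cinnamoyl Weinreb amide 24, which carries ring B from isovanillin.
- The strategy rests on ring A, a fully substituted 1,3,5-trioxygenated benzene: C5 (OH), C6 (prenyl), C7 (OMe), C8 (prenyl), C8a (O), C4a (H). This is the pattern a vinylketene and an ynol ether produce.
- Ring A comes from a Danheiser benzannulation of 3-silyloxycyclobutenone 7 (supplies C5, C8, C8a, C4a) with methoxyalkyne 13 (supplies C6, C7). It forms C5–C6 and C7–C8 and re-forms C5–C4a; both prenyl groups arrive on the building blocks.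
- Cyclobutenone 7 comes from siloxyalkyne 6 and ketene, and 6 from 5-methylhex-4-en-1-yne 3. Alkyne 13 comes from trichloroethylene, methanol and prenyl bromide.
- Ring order: ring B is bought, ring A is made in step 6, ring C is closed in step 13.

Key step: step 6

Assumption: ketene is supplied as a gas from pyrolysis of acetone; the target has no stereocentre, and compounds 15, 28, F5 and F6 are racemic.

**Step 1**
Reactants: 1 ethynylmagnesium bromide; 2 prenyl bromide
Product: 3 5-methylhex-4-en-1-yne
Conditions: 1 (excess), CuCl (cat.), THF, 0 → 50 °C; fractional distillation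
Reagents that add atoms: none
Why: Copper-catalysed coupling of an alkynyl Grignard reagent with an allylic bromide, in which attack at the unhindered primary carbon of the prenyl unit should dominate over the SN2' mode and the excess of acetylide suppresses double alkylation.

**Step 2**
Reactants: 3 5-methylhex-4-en-1-yne
Product: 6 triisopropyl[(5-methylhex-4-en-1-yn-1-yl)oxy]silane, via lithium acetylide 4 (not isolated), via lithium ynolate 5 (not isolated)
Conditions: n-BuLi, THF, −78 °C; t-BuOOLi [from t-BuOOH + LiN(SiMe3)2], −78 → 0 °C; TIPSOTf, −78 → 0 °C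
Reagents that add atoms: tert-butyl hydroperoxide CC(C)(C)OO; triisopropylsilyl trifluoromethanesulfonate CC(C)[Si](C(C)C)(C(C)C)OS(=O)(=O)C(F)(F)F
Why: Julia oxidation of the lithium acetylide by the electrophilic oxygen of the lithium peroxide gives the ynolate, which the bulky silyl triflate traps on oxygen (Kozmin siloxyalkyne synthesis), the acetylenic hydrogen being removed faster than the doubly activated C3 hydrogens at −78 °C.

**Step 3**
Reactants: 6 triisopropyl[(5-methylhex-4-en-1-yn-1-yl)oxy]silane
Product: 7 2-(3-methylbut-2-en-1-yl)-3-[(triisopropylsilyl)oxy]cyclobut-2-en-1-one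
Conditions: ketene (gas, excess), CH2Cl2, 0 °C → rt
Reagents that add atoms: ketene C=C=O
Why: Thermal (2+2) cycloaddition of ketene with an electron-rich siloxyalkyne, in which the alkyne carbon remote from oxygen attacks the ketene carbonyl carbon so that the prenyl group lands on C2 and the silyloxy group on C3 of the cyclobutenone.

**Step 4**
Reactants: 8 trichloroethylene
Product: 10 (E)-1,2-dichloro-1-methoxyethene, via dichloroethyne 9 (not isolated)
Conditions: KH, MeOH, THF, 0 °C; then 8, −50 °C → rt; used as a distilled THF solution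
Reagents that add atoms: methanol CO
Why: Greene dichlorovinyl ether synthesis, in which methoxide eliminates HCl from trichloroethylene and adds anti to the dichloroethyne formed, which stays in solution and is never isolated.

**Step 5**
Reactants: 10 (E)-1,2-dichloro-1-methoxyethene; 2 prenyl bromide
Product: 13 1-methoxy-5-methylhex-4-en-1-yne, via chloro(methoxy)ethyne 11 (not isolated), via lithium methoxyacetylide 12 (not isolated)
Conditions: n-BuLi (2 equiv), THF, −78 → −40 °C; then 2, HMPA, −78 °C → rt
Reagents that add atoms: none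
Why: Greene alkynyl ether synthesis, in which n-BuLi effects elimination to the chloroalkynyl ether and then chlorine–lithium exchange, and the lithium alkoxyacetylide is C-alkylated at the primary carbon of the reactive allylic bromide (SN2).

**Step 6**
Reactants: 7 2-(3-methylbut-2-en-1-yl)-3-[(triisopropylsilyl)oxy]cyclobut-2-en-1-one; 13 1-methoxy-5-methylhex-4-en-1-yne
Product: 18 3-methoxy-2,4-bis(3-methylbut-2-en-1-yl)-5-[(triisopropylsilyl)oxy]phenol, via vinylketene 14 (not isolated), via vinylcyclobutenone 15 (not isolated), via dienylketene 16 (not isolated), via cyclohexadienone 17 (not isolated)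
Conditions: 13 (2 equiv), toluene, 110 °C, sealed tube, argon
Reagents that add atoms: none
Why: Danheiser benzannulation: heating opens cyclobutenone 7 by four-electron electrocyclic cleavage of its C1–C4 bond to vinylketene 14, whose ketene carbon is attacked by the prenyl-bearing carbon of ynol ether 13 in a regiospecific (2+2) cycloaddition that gives 15. Four-electron opening of 15 gives dienylketene 16, and ring A closes by a six-electron electrocyclisation in which the ketene carbon (future C5) bonds to the terminal methylene (future C4a), after which dienone 17 tautomerises to the phenol. The closest precedent is the benzannulation of cyclobutenones with alkoxy- and silyloxyalkynes, here with an uncommon 3-silyloxycyclobutenone whose vinylogous ester stabilisation is expected to call for the higher temperature. No stereocentre is formed. The one selectivity needed is the orientation of the (2+2) step, which is fixed by the polarisation of the ynol ether (nucleophilic at the carbon remote from OMe) and places a prenyl group next to the new hydroxyl and the OMe between the two prenyl groups; the methyl ynol ether has no β-hydrogen and so cannot fragment to a ketene at this temperature.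

**Step 7**
Reactants: 18 3-methoxy-2,4-bis(3-methylbut-2-en-1-yl)-5-[(triisopropylsilyl)oxy]phenol
Product: 19 5-methoxy-4,6-bis(3-methylbut-2-en-1-yl)benzene-1,3-diol
Conditions: TBAF, THF, 0 °C; aq. NH4Cl
Reagents that add atoms: none
Why: Fluoride cleavage of the aryl silyl ether, giving a resorcinol with a mirror plane through C7 and C4a so that the two oxygens flanking C4a no longer need to be told apart.

**Step 8**
Reactants: 19 5-methoxy-4,6-bis(3-methylbut-2-en-1-yl)benzene-1,3-diol
Product: 20 3-methoxy-1,5-bis(methoxymethoxy)-2,4-bis(3-methylbut-2-en-1-yl)benzene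
Conditions: MOMCl (excess), iPr2NEt, CH2Cl2, 0 °C → rt
Reagents that add atoms: chloromethyl methyl ether COCCl
Why: O-alkylation of both phenols to MOM acetals, chosen because two MOM ethers are the best pair of directing groups for metalation at C4a, whereas an aryl silyl ether would shield that carbon and undergo 1,3 O-to-C silyl shift once lithiated.

**Step 9**
Reactants: 21 isovanillin
Product: 22 4-methoxy-3-(methoxymethoxy)benzaldehyde
Conditions: MOMCl, iPr2NEt, CH2Cl2, 0 °C → rt
Reagents that add atoms: chloromethyl methyl ether COCCl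
Why: Standard MOM protection of the ring B phenol so that it cannot quench the aryllithium of step 11.

**Step 10**
Reactants: 22 4-methoxy-3-(methoxymethoxy)benzaldehyde; 23 diethyl {2-[methoxy(methyl)amino]-2-oxoethyl}phosphonate
Product: 24 (2E)-N-methoxy-3-[4-methoxy-3-(methoxymethoxy)phenyl]-N-methylprop-2-enamide
Conditions: NaH, THF, 0 °C → rt
Reagents that add atoms: none
Why: Horner–Wadsworth–Emmons olefination with a stabilised phosphonate anion, which should give the E-alkene.

**Step 11**
Reactants: 20 3-methoxy-1,5-bis(methoxymethoxy)-2,4-bis(3-methylbut-2-en-1-yl)benzene; 24 (2E)-N-methoxy-3-[4-methoxy-3-(methoxymethoxy)phenyl]-N-methylprop-2-enamide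
Product: 26 (2E)-1-[4-methoxy-2,6-bis(methoxymethoxy)-3,5-bis(3-methylbut-2-en-1-yl)phenyl]-3-[4-methoxy-3-(methoxymethoxy)phenyl]prop-2-en-1-one, via aryllithium 25 (not isolated)
Conditions: n-BuLi, THF, 0 °C; then 24, −78 → 0 °C; aq. NH4Cl
Reagents that add atoms: none
Why: Directed ortho-metalation at the only ring hydrogen, flanked by two MOM ethers, followed by 1,2-addition to the Weinreb amide, whose chelated tetrahedral intermediate prevents over-addition and conjugate addition and so delivers the C4–C4a bond of the chalcone.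

**Step 12**
Reactants: 26 (2E)-1-[4-methoxy-2,6-bis(methoxymethoxy)-3,5-bis(3-methylbut-2-en-1-yl)phenyl]-3-[4-methoxy-3-(methoxymethoxy)phenyl]prop-2-en-1-one
Product: 27 (2E)-1-[2-hydroxy-4-methoxy-6-(methoxymethoxy)-3,5-bis(3-methylbut-2-en-1-yl)phenyl]-3-[4-methoxy-3-(methoxymethoxy)phenyl]prop-2-en-1-one
Conditions: HCl (cat.), MeOH–THF, 0 °C → rt, quenched with NaHCO3 once 26 is consumed
Reagents that add atoms: none
Why: Acid-catalysed acetal methanolysis in which a MOM ether ortho to the ketone should leave first because the phenol released is held by a hydrogen bond to the carbonyl oxygen, while the remaining ortho MOM and the ring B MOM lack this assistance; the two ortho acetals are equivalent by symmetry, so only the degree of cleavage has to be controlled.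

**Step 13**
Reactants: 27 (2E)-1-[2-hydroxy-4-methoxy-6-(methoxymethoxy)-3,5-bis(3-methylbut-2-en-1-yl)phenyl]-3-[4-methoxy-3-(methoxymethoxy)phenyl]prop-2-en-1-one
Product: 29 3-hydroxy-7-methoxy-5-(methoxymethoxy)-2-[4-methoxy-3-(methoxymethoxy)phenyl]-6,8-bis(3-methylbut-2-en-1-yl)-4H-chromen-4-one, via dihydroflavonol 28 (not isolated)
Conditions: 30% aq. H2O2, aq. NaOH, MeOH–THF, 0 °C → rt
Reagents that add atoms: hydrogen peroxide OO
Why: Algar–Flynn–Oyamada reaction, in which the phenoxide closes ring C by six-membered oxa-Michael attack on the enone while the enolate is hydroxylated by peroxide, and the 3-hydroxyflavanone is oxidised on to the flavonol; the para-methoxy group of ring B favours this mode over aurone formation and the trisubstituted prenyl alkenes are inert to nucleophilic peroxide.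

**Step 14**
Reactants: 29 3-hydroxy-7-methoxy-5-(methoxymethoxy)-2-[4-methoxy-3-(methoxymethoxy)phenyl]-6,8-bis(3-methylbut-2-en-1-yl)-4H-chromen-4-one
Product: 30 3,5-dihydroxy-2-(3-hydroxy-4-methoxyphenyl)-7-methoxy-6,8-bis(3-methylbut-2-en-1-yl)-4H-chromen-4-one
Conditions: HCl (2 M in MeOH), THF, rt → 40 °C
Reagents that add atoms: none
Why: Mild acid methanolysis of the two remaining MOM acetals, under which the liberated 5-hydroxyl is tied up in a hydrogen bond to the C4 carbonyl and should not cyclise onto the C6 prenyl group.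

**Compound list**
1 | ethynylmagnesium bromide | C#C[Mg]Br | starting material
2 | prenyl bromide (1-bromo-3-methylbut-2-ene) | CC(C)=CCBr | starting material
3 | 5-methylhex-4-en-1-yne | C#CCC=C(C)C | intermediate
4 | lithium 5-methylhex-4-en-1-yn-1-ide | [Li+].[C-]#CCC=C(C)C | intermediate (not isolated)
5 | lithium 5-methylhex-4-en-1-yn-1-olate | [Li+].[O-]C#CCC=C(C)C | intermediate (not isolated)
6 | triisopropyl[(5-methylhex-4-en-1-yn-1-yl)oxy]silane | CC(C)=CCC#CO[Si](C(C)C)(C(C)C)C(C)C | intermediate
7 | 2-(3-methylbut-2-en-1-yl)-3-[(triisopropylsilyl)oxy]cyclobut-2-en-1-one | O=C1CC(O[Si](C(C)C)(C(C)C)C(C)C)=C1CC=C(C)C | intermediate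
8 | trichloroethylene | ClC=C(Cl)Cl | starting material
9 | dichloroethyne | ClC#CCl | intermediate (not isolated)
10 | (E)-1,2-dichloro-1-methoxyethene | CO/C(Cl)=C\Cl | intermediate
11 | 1-chloro-2-methoxyethyne | COC#CCl | intermediate (not isolated)
12 | lithium methoxyethynide | [Li+].[C-]#COC | intermediate (not isolated)
13 | 1-methoxy-5-methylhex-4-en-1-yne | COC#CCC=C(C)C | intermediate
14 | 2-(3-methylbut-2-en-1-yl)-3-[(triisopropylsilyl)oxy]buta-1,3-dien-1-one | O=C=C(CC=C(C)C)C(=C)O[Si](C(C)C)(C(C)C)C(C)C | intermediate (not isolated)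
15 | racemic 3-methoxy-2,4-bis(3-methylbut-2-en-1-yl)-4-{1-[(triisopropylsilyl)oxy]ethenyl}cyclobut-2-en-1-one | O=C1C(CC=C(C)C)=C(OC)C1(CC=C(C)C)C(=C)O[Si](C(C)C)(C(C)C)C(C)C | intermediate (not isolated)
16 | (3E)-3-methoxy-2,4-bis(3-methylbut-2-en-1-yl)-5-[(triisopropylsilyl)oxy]hexa-1,3,5-trien-1-one | O=C=C(CC=C(C)C)/C(OC)=C(CC=C(C)C)\C(=C)O[Si](C(C)C)(C(C)C)C(C)C | intermediate (not isolated)
17 | 3-methoxy-2,4-bis(3-methylbut-2-en-1-yl)-5-[(triisopropylsilyl)oxy]cyclohexa-2,4-dien-1-one | O=C1CC(O[Si](C(C)C)(C(C)C)C(C)C)=C(CC=C(C)C)C(OC)=C1CC=C(C)C | intermediate (not isolated)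
18 | 3-methoxy-2,4-bis(3-methylbut-2-en-1-yl)-5-[(triisopropylsilyl)oxy]phenol | Oc1cc(O[Si](C(C)C)(C(C)C)C(C)C)c(CC=C(C)C)c(OC)c1CC=C(C)C | intermediate
19 | 5-methoxy-4,6-bis(3-methylbut-2-en-1-yl)benzene-1,3-diol | COc1c(CC=C(C)C)c(O)cc(O)c1CC=C(C)C | intermediate
20 | 3-methoxy-1,5-bis(methoxymethoxy)-2,4-bis(3-methylbut-2-en-1-yl)benzene | COCOc1cc(OCOC)c(CC=C(C)C)c(OC)c1CC=C(C)C | intermediate
21 | isovanillin (3-hydroxy-4-methoxybenzaldehyde) | COc1ccc(C=O)cc1O | starting material
22 | 4-methoxy-3-(methoxymethoxy)benzaldehyde | COCOc1cc(C=O)ccc1OC | intermediate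
23 | diethyl {2-[methoxy(methyl)amino]-2-oxoethyl}phosphonate | CCOP(=O)(CC(=O)N(C)OC)OCC | starting material
24 | (2E)-N-methoxy-3-[4-methoxy-3-(methoxymethoxy)phenyl]-N-methylprop-2-enamide | COCOc1cc(/C=C/C(=O)N(C)OC)ccc1OC | intermediate
25 | [4-methoxy-2,6-bis(methoxymethoxy)-3,5-bis(3-methylbut-2-en-1-yl)phenyl]lithium | [Li]c1c(OCOC)c(CC=C(C)C)c(OC)c(CC=C(C)C)c1OCOC | intermediate (not isolated)
26 | (2E)-1-[4-methoxy-2,6-bis(methoxymethoxy)-3,5-bis(3-methylbut-2-en-1-yl)phenyl]-3-[4-methoxy-3-(methoxymethoxy)phenyl]prop-2-en-1-one | COCOc1c(CC=C(C)C)c(OC)c(CC=C(C)C)c(OCOC)c1C(=O)/C=C/c1ccc(OC)c(OCOC)c1 | intermediate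
27 | (2E)-1-[2-hydroxy-4-methoxy-6-(methoxymethoxy)-3,5-bis(3-methylbut-2-en-1-yl)phenyl]-3-[4-methoxy-3-(methoxymethoxy)phenyl]prop-2-en-1-one | COCOc1c(CC=C(C)C)c(OC)c(CC=C(C)C)c(O)c1C(=O)/C=C/c1ccc(OC)c(OCOC)c1 | intermediate
28 | racemic trans-3-hydroxy-7-methoxy-5-(methoxymethoxy)-2-[4-methoxy-3-(methoxymethoxy)phenyl]-6,8-bis(3-methylbut-2-en-1-yl)-2,3-dihydro-4H-chromen-4-one (one enantiomer drawn) | COc1ccc(cc1OCOC)[C@@H]2[C@H](C(=O)c3c(O2)c(CC=C(C)C)c(OC)c(CC=C(C)C)c3OCOC)O | intermediate (not isolated)
29 | 3-hydroxy-7-methoxy-5-(methoxymethoxy)-2-[4-methoxy-3-(methoxymethoxy)phenyl]-6,8-bis(3-methylbut-2-en-1-yl)-4H-chromen-4-one | COCOc1cc(-c2oc3c(CC=C(C)C)c(OC)c(CC=C(C)C)c(OCOC)c3c(=O)c2O)ccc1OC | intermediate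
30 | 3,5-dihydroxy-2-(3-hydroxy-4-methoxyphenyl)-7-methoxy-6,8-bis(3-methylbut-2-en-1-yl)-4H-chromen-4-one | COc1ccc(-c2oc3c(CC=C(C)C)c(OC)c(CC=C(C)C)c(O)c3c(=O)c2O)cc1O | target

**Step count**
Total: 14 steps. Longest linear sequence: 10 steps (1, 2, 3, 6, 7, 8, 11, 12, 13, 14).

**Steps most likely to fail**

Step 6. The four-electron opening of the donor-stabilised cyclobutenone may be too slow, so that thermal decay of the two electron-rich partners and O-acylation of the product phenol by the vinylketene outrun the annulation. The fallback gives up the annulation and builds the ring A pattern by classical C-prenylation; it sets out from prenyl bromide 2 and comes back at chalcone 27. Commercial 2,4,6-trihydroxyacetophenone is C-prenylated twice with 2 in cold aqueous KOH to give 1-[2,4,6-trihydroxy-3,5-bis(3-methylbut-2-en-1-yl)phenyl]ethan-1-one F1, which is separated from mono- and over-prenylated material. The para hydroxyl, the only one not chelated to the acetyl group, is methylated (MeI, K2CO3, acetone) to 1-[2,6-dihydroxy-4-methoxy-3,5-bis(3-methylbut-2-en-1-yl)phenyl]ethan-1-one F2. One of the two equivalent chelated hydroxyls is protected (MOMCl, iPr2NEt, CH2Cl2) to give 1-[2-hydroxy-4-methoxy-6-(methoxymethoxy)-3,5-bis(3-methylbut-2-en-1-yl)phenyl]ethan-1-one F3. Claisen–Schmidt condensation of F3 with aldehyde 22 (KOH, EtOH) gives 27. This route is known chemistry but forfeits the regiocontrol of the annulation.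

Step 13. The carbonyl of the doubly ortho-substituted chalcone is twisted out of conjugation, so five-membered closure to the aurone or stalling at partial oxidation may compete with flavonol formation. The fallback separates epoxidation, ring closure and dehydrogenation; it sets out from chalcone 26 and comes back at target 30. Weitz–Scheffer epoxidation of 26 (H2O2, NaOH, MeOH–THF), which has no free phenol and so no aurone pathway, gives racemic [4-methoxy-2,6-bis(methoxymethoxy)-3,5-bis(3-methylbut-2-en-1-yl)phenyl]{trans-3-[4-methoxy-3-(methoxymethoxy)phenyl]oxiran-2-yl}methanone F5. HCl in MeOH–THF removes the MOM groups and lets a liberated phenol open the epoxide at the benzylic carbon, giving racemic trans-3,5-dihydroxy-2-(3-hydroxy-4-methoxyphenyl)-7-methoxy-6,8-bis(3-methylbut-2-en-1-yl)-2,3-dihydro-4H-chromen-4-one F6. Base-mediated air oxidation of F6 (pyridine, 90 °C) dehydrogenates C2–C3 to give 30.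

Step 12. Acetal cleavage may run on to the diol or take the ring B acetal, and a liberated phenol may cyclise onto the neighbouring prenyl group under acid. The fallback replaces selective deprotection by selective protection; it sets out from chalcone 26 and comes back at chalcone 27. All three MOM groups are removed (HCl, MeOH–THF, rt) to give (2E)-1-[2,6-dihydroxy-4-methoxy-3,5-bis(3-methylbut-2-en-1-yl)phenyl]-3-(3-hydroxy-4-methoxyphenyl)prop-2-en-1-one F4. Treatment of F4 with two equivalents of MOMCl and iPr2NEt in CH2Cl2 protects the ring B phenol and one of the two equivalent ortho hydroxyls; the other stays free because of its hydrogen bond to the carbonyl, which gives 27.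

**Further compounds**
F1 | step 6 | 1-[2,4,6-trihydroxy-3,5-bis(3-methylbut-2-en-1-yl)phenyl]ethan-1-one | CC(=O)c1c(O)c(CC=C(C)C)c(O)c(CC=C(C)C)c1O
F2 | step 6 | 1-[2,6-dihydroxy-4-methoxy-3,5-bis(3-methylbut-2-en-1-yl)phenyl]ethan-1-one | CC(=O)c1c(O)c(CC=C(C)C)c(OC)c(CC=C(C)C)c1O
F3 | step 6 | 1-[2-hydroxy-4-methoxy-6-(methoxymethoxy)-3,5-bis(3-methylbut-2-en-1-yl)phenyl]ethan-1-one | CC(=O)c1c(O)c(CC=C(C)C)c(OC)c(CC=C(C)C)c1OCOC
F4 | step 12 | (2E)-1-[2,6-dihydroxy-4-methoxy-3,5-bis(3-methylbut-2-en-1-yl)phenyl]-3-(3-hydroxy-4-methoxyphenyl)prop-2-en-1-one | COc1ccc(/C=C/C(=O)c2c(O)c(CC=C(C)C)c(OC)c(CC=C(C)C)c2O)cc1O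
F5 | step 13 | racemic [4-methoxy-2,6-bis(methoxymethoxy)-3,5-bis(3-methylbut-2-en-1-yl)phenyl]{trans-3-[4-methoxy-3-(methoxymethoxy)phenyl]oxiran-2-yl}methanone (one enantiomer drawn) | COCOc1c(CC=C(C)C)c(OC)c(CC=C(C)C)c(OCOC)c1C(=O)[C@@H]1O[C@H]1c1ccc(OC)c(OCOC)c1
F6 | step 13 | racemic trans-3,5-dihydroxy-2-(3-hydroxy-4-methoxyphenyl)-7-methoxy-6,8-bis(3-methylbut-2-en-1-yl)-2,3-dihydro-4H-chromen-4-one (one enantiomer drawn) | COc1ccc(cc1O)[C@@H]2[C@H](C(=O)c3c(O2)c(CC=C(C)C)c(OC)c(CC=C(C)C)c3O)O
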